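**Plan**

- Retrosynthesis (guaianolide numbering: cyclopentane C1–C5; cycloheptane C1, C5–C10; lactone O–C6–C7–C11(=C13)–C12; enol ether bridge C10=C14–O–C4): after removing the O15 silyl group and the O9 acetate, the C9–C10 bond of the seven-membered ring is cut (alkenyl iodide plus aldehyde), then C6–C7 and O6–C12 are cut together.
- The second cut is possible because the trans α-methylene-γ-lactone (ring O6, C6, C7, C11, C12 with exocyclic C11=C13) is the retron of a 2-methoxycarbonylallylboronate adding to a C6 aldehyde. It splits the molecule into fragment A (C1–C6, C10, C14, C15, the 2-oxabicyclo[3.2.1]octene) and fragment B (C7–C9, C11–C13, carrying the C8 ester).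
- Forward: cyclopentane, then bridged δ-lactone (ring O–C4–C5–C1–C10–C14), then iodo enol ether aldehyde (fragment A); fragment B from (R)-glyceraldehyde acetonide through an ynoate; the union closes the γ-lactone; a Nozaki–Hiyama–Kishi reaction closes the seven-membered ring; acetylation and desilylation finish.
- Stereochemistry: C1 from a CBS reduction relayed by a Johnson–Claisen rearrangement; C5 by hydroboration anti to the C1 chain; C4 by addition to the ketone anti to both neighbours; C8 from (R)-glyceraldehyde; the side chain from (S)-2-methylbutanoic acid; C6 and C7 in the union; C9 in the ring closure.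

Key step: step 21

Remark on the chemistry: guaianolide numbering is kept for every intermediate; TBS = tert-butyldimethylsilyl, TBDPS = tert-butyldiphenylsilyl, Bpin = 4,4,5,5-tetramethyl-1,3,2-dioxaborolan-2-yl; where no CIP descriptor is given, the absolute configuration is that of the SMILES in the compound list.

**Fragment A**

Step 1
Reactants: 1 cyclopent-2-en-1-one
Product: 2 2-(hydroxymethyl)cyclopent-2-en-1-one
Conditions: 37% aq. CH2O, imidazole (cat.), THF/H2O, rt
Reagents that add atoms: formaldehyde, C=O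
Why: Morita–Baylis–Hillman reaction: the amine adds to the enone β-carbon, the enolate attacks formaldehyde at the α-carbon and the catalyst is expelled, which puts C6 on C5 without creating a stereocentre.

Step 2
Reactants: 2 2-(hydroxymethyl)cyclopent-2-en-1-one
Product: 3 2-(TBS-oxymethyl)cyclopent-2-en-1-one
Conditions: TBSCl, imidazole, DMF, 0 °C to rt
Reagents that add atoms: tert-butyl(chloro)dimethylsilane, CC(C)(C)[Si](C)(C)Cl
Why: Imidazole-assisted silylation of a primary alcohol; the TBS ether masks O6 until step 13.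

Step 3
Reactants: 3 2-(TBS-oxymethyl)cyclopent-2-en-1-one
Product: 4 (1S)-2-(TBS-oxymethyl)cyclopent-2-en-1-ol
Conditions: (R)-2-methyl-CBS-oxazaborolidine (10 mol%), BH3·SMe2, THF, −20 °C; MeOH quench
Reagents that add atoms: none
Why: Corey–Bakshi–Shibata reduction: the oxazaborolidine–borane complex delivers hydride to one carbonyl face with the α-substituted alkenyl carbon as the large group, which for the (R)-catalyst should give the (1S)-alcohol, and 1,2-reduction outruns hydroboration at low temperature.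

Step 4
Reactants: 4 (1S)-2-(TBS-oxymethyl)cyclopent-2-en-1-ol
Product: 6 ethyl 2-[(1S)-2-(TBS-oxymethyl)cyclopent-2-en-1-yl]acetate, via ketene acetal 5 (not isolated)
Conditions: MeC(OEt)3, EtCO2H (cat.), 140 °C, EtOH distilled off
Reagents that add atoms: triethyl orthoacetate, CC(OCC)(OCC)OCC
Why: Johnson–Claisen rearrangement: ketene acetal 5 undergoes a suprafacial [3,3] shift, so the new C1–C10 bond appears on the ring face that held the C4–O bond and the configuration set in step 3 is transferred to C1.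

Step 5
Reactants: 6 ethyl 2-[(1S)-2-(TBS-oxymethyl)cyclopent-2-en-1-yl]acetate
Product: 8 ethyl 2-[(1S,2S,3R)-3-hydroxy-2-(TBS-oxymethyl)cyclopentyl]acetate (CH2OTBS cis to CH2CO2Et; OH trans to both), via B-alkyl-9-BBN adduct 7 (not isolated)
Conditions: 9-BBN, THF, 60 °C; then 30% H2O2, aq. NaOAc, 0 °C to rt
Reagents that add atoms: hydrogen peroxide, OO
Why: Hydroboration–oxidation: 9-BBN, which leaves the ester alone, adds boron to the less substituted C4 and hydrogen to C5 from the face opposite the C1 side chain, so C6 ends cis to C10, and oxidation proceeds with retention.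

Step 6
Reactants: 8 ethyl 2-[(1S,2S,3R)-3-hydroxy-2-(TBS-oxymethyl)cyclopentyl]acetate
Product: 9 ethyl 2-[(1S,2S)-2-(TBS-oxymethyl)-3-oxocyclopentyl]acetate (cis)
Conditions: Dess–Martin periodinane, NaHCO3, CH2Cl2, 0 °C; used crude
Reagents that add atoms: none
Why: Dess–Martin oxidation under buffered, non-basic conditions should give the cis-2,3-disubstituted cyclopentanone without epimerising C5 or eliminating the β-silyloxy group.

Step 7
Reactants: 9 ethyl 2-[(1S,2S)-2-(TBS-oxymethyl)-3-oxocyclopentyl]acetate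
Product: 11 1-ethenyl-8-(TBS-oxymethyl)-2-oxabicyclo[3.2.1]octan-3-one (CH2OTBS syn to the lactone bridge), via hydroxy ester 10 (not isolated)
Conditions: CH2=CHMgBr, CeCl3, THF, −78 to 0 °C
Reagents that add atoms: vinylmagnesium bromide, C=C[Mg]Br
Why: Organocerium 1,2-addition then lactonisation: the weakly basic vinylcerium reagent attacks the ketone from the face opposite the two cis substituents on C5 and C1, placing O4 cis to C6 and C10, and the alkoxide of 10 closes the bridged δ-lactone onto the cis C14 ester.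

Step 8
Reactants: 11 1-ethenyl-8-(TBS-oxymethyl)-2-oxabicyclo[3.2.1]octan-3-one
Product: 14 1-(hydroxymethyl)-8-(TBS-oxymethyl)-2-oxabicyclo[3.2.1]octan-3-one, via ozonide 12 (not isolated), via aldehyde 13 (not isolated)
Conditions: O3, CH2Cl2, −78 °C; then NaBH4, MeOH, −78 to 0 °C
Reagents that add atoms: ozone, [O-][O+]=O
Why: Ozonolysis with reductive work-up: the only C=C bond is cleaved, and borohydride reduces ozonide 12 and aldehyde 13 to the primary alcohol faster than it attacks the hindered lactone.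

Step 9
Reactants: 14 1-(hydroxymethyl)-8-(TBS-oxymethyl)-2-oxabicyclo[3.2.1]octan-3-one
Product: 15 1-(TBDPS-oxymethyl)-8-(TBS-oxymethyl)-2-oxabicyclo[3.2.1]octan-3-one
Conditions: TBDPSCl, imidazole, DMAP (cat.), DMF, rt
Reagents that add atoms: tert-butyl(chloro)diphenylsilane, CC(C)(C)[Si](Cl)(c1ccccc1)c1ccccc1
Why: Silylation of the neopentyl-type primary alcohol gives the robust TBDPS ether that is kept until the last step and later screens the C4 flank of the aldehyde.

Step 10
Reactants: 15 1-(TBDPS-oxymethyl)-8-(TBS-oxymethyl)-2-oxabicyclo[3.2.1]octan-3-one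
Product: 16 1-(TBDPS-oxymethyl)-8-(TBS-oxymethyl)-2-oxabicyclo[3.2.1]octan-3-ol (lactol, anomer mixture)
Conditions: DIBAL-H, CH2Cl2, −78 °C; Rochelle salt work-up
Reagents that add atoms: none
Why: Partial reduction of a lactone by DIBAL-H stops at the tetrahedral aluminium acetal at low temperature and gives the lactol on work-up.

Step 11
Reactants: 16 1-(TBDPS-oxymethyl)-8-(TBS-oxymethyl)-2-oxabicyclo[3.2.1]octan-3-ol
Product: 18 1-(TBDPS-oxymethyl)-8-(TBS-oxymethyl)-2-oxabicyclo[3.2.1]oct-3-ene, via anomeric mesylate 17 (not isolated)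
Conditions: MsCl, Et3N, THF, 0 to 65 °C
Reagents that add atoms: none
Why: Lactol dehydration: mesylate 17 ionises to an oxocarbenium ion that loses H10 (E1), giving the C10=C14 enol ether inside the three-atom bridge and not at a bridgehead.

Step 12
Reactants: 18 1-(TBDPS-oxymethyl)-8-(TBS-oxymethyl)-2-oxabicyclo[3.2.1]oct-3-ene
Product: 19 4-iodo-1-(TBDPS-oxymethyl)-8-(TBS-oxymethyl)-2-oxabicyclo[3.2.1]oct-3-ene
Conditions: NIS, AgNO3 (20 mol%), MeCN, 60 °C
Reagents that add atoms: N-iodosuccinimide, O=C1CCC(=O)N1I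
Why: Electrophilic iodination of an enol ether at its β-carbon (the method used for 2-iodoglycals): iodonium attack at C10 gives an oxocarbenium ion that loses H10 and restores the C10=C14 bond.

Step 13
Reactants: 19 4-iodo-1-(TBDPS-oxymethyl)-8-(TBS-oxymethyl)-2-oxabicyclo[3.2.1]oct-3-ene
Product: 20 [4-iodo-1-(TBDPS-oxymethyl)-2-oxabicyclo[3.2.1]oct-3-en-8-yl]methanol
Conditions: HF·pyridine, pyridine, THF, 0 °C to rt
Reagents that add atoms: none
Why: Chemoselective desilylation: buffered HF·pyridine cleaves the unhindered primary TBS ether much faster than the neopentyl TBDPS ether and should be too weakly acidic to hydrate the iodo enol ether.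

Step 14
Reactants: 20 [4-iodo-1-(TBDPS-oxymethyl)-2-oxabicyclo[3.2.1]oct-3-en-8-yl]methanol
Product: 21 4-iodo-1-(TBDPS-oxymethyl)-2-oxabicyclo[3.2.1]oct-3-ene-8-carbaldehyde (fragment A; formyl group syn to the O2–C3=C4 bridge)
Conditions: Dess–Martin periodinane, NaHCO3, CH2Cl2, 0 °C; used at once
Reagents that add atoms: none
Why: Dess–Martin oxidation of a primary alcohol; the buffered neutral medium avoids epimerisation at C5 and β-elimination of the C4–O bond.

**Fragment B**

Step 15
Reactants: 22 (R)-2,3-O-isopropylideneglyceraldehyde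
Product: 23 (4S)-4-(2,2-dibromoethenyl)-2,2-dimethyl-1,3-dioxolane
Conditions: CBr4, PPh3, Et3N, CH2Cl2, 0 °C
Reagents that add atoms: carbon tetrabromide, BrC(Br)(Br)Br
Why: First stage of the Corey–Fuchs reaction (Wittig olefination with the dibromomethylene ylide); the buffered conditions leave the α-stereocentre, the future C8, untouched.

Step 16
Reactants: 23 (4S)-4-(2,2-dibromoethenyl)-2,2-dimethyl-1,3-dioxolane
Product: 25 methyl 3-[(4S)-2,2-dimethyl-1,3-dioxolan-4-yl]prop-2-ynoate, via lithium acetylide 24 (not isolated)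
Conditions: n-BuLi (2.1 equiv), THF, −78 °C; then ClCO2Me, −78 to 0 °C
Reagents that add atoms: methyl chloroformate, COC(=O)Cl
Why: Second stage of the Corey–Fuchs reaction: bromine–lithium exchange, carbenoid rearrangement and deprotonation give acetylide 24, which is acylated by the chloroformate.

Step 17
Reactants: 25 methyl 3-[(4S)-2,2-dimethyl-1,3-dioxolan-4-yl]prop-2-ynoate
Product: 26 methyl (4S)-4,5-dihydroxypent-2-ynoate
Conditions: AcOH/H2O 4:1, 40 °C
Reagents that add atoms: none
Why: Acid-catalysed acetonide hydrolysis; the linear alkyne keeps the freed C8 hydroxyl from lactonising onto the ester.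

Step 18
Reactants: 26 methyl (4S)-4,5-dihydroxypent-2-ynoate
Product: 27 methyl (4S)-4-hydroxy-5-(TBS-oxy)pent-2-ynoate
Conditions: TBSCl (1.05 equiv), imidazole, CH2Cl2, −20 to 0 °C
Reagents that add atoms: tert-butyl(chloro)dimethylsilane, CC(C)(C)[Si](C)(C)Cl
Why: Sterically controlled silylation of the primary hydroxyl in preference to the secondary propargylic one.

Step 19
Reactants: 27 methyl (4S)-4-hydroxy-5-(TBS-oxy)pent-2-ynoate; 28 (S)-2-methylbutanoic acid
Product: 29 methyl (4S)-4-{[(2S)-2-methylbutanoyl]oxy}-5-(TBS-oxy)pent-2-ynoate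
Conditions: EDC·HCl, DMAP (10 mol%), CH2Cl2, 0 °C
Reagents that add atoms: none
Why: Steglich esterification through the O-acylisourea and acylpyridinium ion; low temperature and little DMAP limit epimerisation of the α-branched acid and base-induced isomerisation of the ynoate.

Step 20
Reactants: 29 methyl (4S)-4-{[(2S)-2-methylbutanoyl]oxy}-5-(TBS-oxy)pent-2-ynoate
Product: 31 methyl (2Z,4S)-4-{[(2S)-2-methylbutanoyl]oxy}-2-(Bpin-methyl)-5-(TBS-oxy)pent-2-enoate (fragment B; C8 cis to the ester and trans to CH2B), via alkenylalane 30 (not isolated)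
Conditions: DIBAL-H, HMPA, THF, 0 °C; then ICH2Bpin, 0 °C to rt; Rochelle salt work-up
Reagents that add atoms: 2-(iodomethyl)-4,4,5,5-tetramethyl-1,3,2-dioxaborolane, ICB1OC(C)(C)C(C)(C)O1
Why: Conjugate hydroalumination of the ynoate by the DIBAL-H–HMPA complex then C-alkylation: hydride adds to C7 and aluminium to C11 on the same side, and alkylation of 30 with retention leaves C8 cis to the ester, the isomer that an SN2′ borylation of a Baylis–Hillman acetate would not give and the one that leads to trans-lactones.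

**Union and end game**

Step 21
Reactants: 21 fragment A aldehyde; 31 fragment B allylboronate
Product: 33 trans α-methylene-γ-butyrolactone joining both fragments (C10 iodide, O9-TBS and O15-TBDPS in place), via borate ester 32 (not isolated)
Conditions: 31 (1.5 equiv), toluene (1 M), 100 °C, sealed tube, 72 h
Reagents that add atoms: none
Why: The aldehyde oxygen of 21 binds the boron of 31 and the pair reacts through a closed six-membered chair, the closest known type being the thermal addition of γ-substituted 2-alkoxycarbonylallylboronates to aldehydes with in situ lactonisation: C7 bonds to C6 while the double bond moves to C11=C13, giving borate 32. The B–O oxygen of 32 then attacks the methyl ester (5-exo-trig acyl substitution) and closes the γ-lactone with loss of MeOBpin. The trans (anti) relation of C6 and C7 follows from the chair, in which the bicyclic residue on C6 is equatorial and C8, held trans to CH2B in the configurationally stable boronate, is equatorial too. The absolute sense at C7 is set by C8: with H8 eclipsing the ester-bearing alkene carbon (allylic 1,3-strain), the aldehyde should add anti to the CH2OTBS group and syn to the smaller acyloxy group. The same C6 face should be preferred by the aldehyde itself, whose formyl group lies over the O–C14=C10 bridge with its oxygen turned outward and is approached from the C1 flank because the C4 flank is screened by CH2OTBDPS, so the two partners are expected to be matched. The step needs this trans and facial selectivity plus chemoselectivity for the aldehyde, and neutral heating leaves the iodo enol ether, both silyl ethers and the C8 ester untouched.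

Step 22
Reactants: 33 coupled lactone
Product: 34 C9 primary alcohol
Conditions: HF·pyridine, pyridine, THF, 0 °C
Reagents that add atoms: none
Why: Selective cleavage of the primary TBS ether at O9 as in step 13; the mildly acidic buffer suppresses migration of the C8 ester to O9.

Step 23
Reactants: 34 C9 primary alcohol
Product: 35 C9 aldehyde
Conditions: Dess–Martin periodinane, NaHCO3, CH2Cl2, 0 °C; used at once
Reagents that add atoms: none
Why: Dess–Martin oxidation to the α-acyloxy aldehyde under buffered conditions that should not epimerise C8.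

Step 24
Reactants: 35 C9 aldehyde
Product: 36 tricyclic 9α-alcohol (15-O-TBDPS; OH trans to the 8β ester)
Conditions: CrCl2 (8 equiv), NiCl2 (2 mol%), DMSO/THF, rt, 2 mM, slow addition
Reagents that add atoms: none
Why: Nozaki–Hiyama–Kishi reaction: nickel inserts into the C10–I bond, transmetalation gives an alkenylchromium species of trivalent chromium that adds to the C9 aldehyde (7-exo-trig), and the alcohol trans to the C8 ester should be favoured because the ring then closes with both oxygen substituents pseudo-equatorial.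

Step 25
Reactants: 36 tricyclic 9α-alcohol
Product: 37 9-O-acetate (15-O-TBDPS)
Conditions: Ac2O, DMAP (cat.), pyridine, CH2Cl2, 0 °C to rt
Reagents that add atoms: acetic anhydride, CC(=O)OC(C)=O
Why: DMAP-catalysed acetylation of the secondary allylic alcohol, fast enough to outrun migration of the neighbouring ester.

Step 26
Reactants: 37 9-O-acetate
Product: 38 CNP0013863.2 (target)
Conditions: TBAF, AcOH (1:1), THF, 0 °C to rt
Reagents that add atoms: none
Why: Fluoride cleavage of the TBDPS ether; buffering with acetic acid should keep the medium from adding to the α-methylene lactone, moving the esters or hydrating the enol ether.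

**Compound list**

1 | cyclopent-2-en-1-one | O=C1C=CCC1 | starting material
2 | 2-(hydroxymethyl)cyclopent-2-en-1-one | O=C1CCC=C1CO | intermediate
3 | 2-(TBS-oxymethyl)cyclopent-2-en-1-one | O=C1CCC=C1CO[Si](C)(C)C(C)(C)C | intermediate
4 | (1S)-2-(TBS-oxymethyl)cyclopent-2-en-1-ol | CC(C)(C)[Si](C)(C)OCC1=CCC[C@@H]1O | intermediate
5 | 1-ethoxyethenyl ether of 4 (ketene acetal) | CC(C)(C)[Si](C)(C)OCC1=CCC[C@@H]1OC(=C)OCC | intermediate (not isolated)
6 | ethyl 2-[(1S)-2-(TBS-oxymethyl)cyclopent-2-en-1-yl]acetate | CC(C)(C)[Si](C)(C)OCC1=CCC[C@H]1CC(=O)OCC | intermediate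
7 | ethyl 2-[3-(9-borabicyclo[3.3.1]nonan-9-yl)-2-(TBS-oxymethyl)cyclopentyl]acetate (boron trans to both side chains) | CC(C)(C)[Si](C)(C)OC[C@@H]1[C@H](CC(=O)OCC)CC[C@H]1B2C3CCCC2CCC3 | intermediate (not isolated)
8 | ethyl 2-[(1S,2S,3R)-3-hydroxy-2-(TBS-oxymethyl)cyclopentyl]acetate | CC(C)(C)[Si](C)(C)OC[C@@H]1[C@H](CC(=O)OCC)CC[C@H]1O | intermediate
9 | ethyl 2-[(1S,2S)-2-(TBS-oxymethyl)-3-oxocyclopentyl]acetate | CC(C)(C)[Si](C)(C)OC[C@@H]1[C@H](CC(=O)OCC)CCC1=O | intermediate
10 | ethyl 2-[3-ethenyl-3-hydroxy-2-(TBS-oxymethyl)cyclopentyl]acetate (OH, CH2OTBS and CH2CO2Et all cis; present as its alkoxide) | CC(C)(C)[Si](C)(C)OC[C@@H]1[C@H](CC(=O)OCC)CC[C@@]1(O)C=C | intermediate (not isolated)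
11 | 1-ethenyl-8-(TBS-oxymethyl)-2-oxabicyclo[3.2.1]octan-3-one (CH2OTBS syn to the lactone bridge) | CC(C)(C)[Si](C)(C)OC[C@@H]1[C@H]2CC[C@]1(C=C)OC(=O)C2 | intermediate
12 | 1-(1,2,4-trioxolan-3-yl)-8-(TBS-oxymethyl)-2-oxabicyclo[3.2.1]octan-3-one | CC(C)(C)[Si](C)(C)OC[C@@H]1[C@H]2CC[C@]1(C3OCOO3)OC(=O)C2 | intermediate (not isolated)
13 | 3-oxo-8-(TBS-oxymethyl)-2-oxabicyclo[3.2.1]octane-1-carbaldehyde | CC(C)(C)[Si](C)(C)OC[C@@H]1[C@H]2CC[C@]1(C=O)OC(=O)C2 | intermediate (not isolated)
14 | 1-(hydroxymethyl)-8-(TBS-oxymethyl)-2-oxabicyclo[3.2.1]octan-3-one | CC(C)(C)[Si](C)(C)OC[C@@H]1[C@H]2CC[C@]1(CO)OC(=O)C2 | intermediate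
15 | 1-(TBDPS-oxymethyl)-8-(TBS-oxymethyl)-2-oxabicyclo[3.2.1]octan-3-one | CC(C)(C)[Si](C)(C)OC[C@@H]1[C@H]2CC[C@]1(CO[Si](c3ccccc3)(c3ccccc3)C(C)(C)C)OC(=O)C2 | intermediate
16 | 1-(TBDPS-oxymethyl)-8-(TBS-oxymethyl)-2-oxabicyclo[3.2.1]octan-3-ol | CC(C)(C)[Si](C)(C)OC[C@@H]1[C@H]2CC[C@]1(CO[Si](c3ccccc3)(c3ccccc3)C(C)(C)C)OC(O)C2 | intermediate
17 | 1-(TBDPS-oxymethyl)-8-(TBS-oxymethyl)-2-oxabicyclo[3.2.1]octan-3-yl methanesulfonate | CC(C)(C)[Si](C)(C)OC[C@@H]1[C@H]2CC[C@]1(CO[Si](c3ccccc3)(c3ccccc3)C(C)(C)C)OC(OS(C)(=O)=O)C2 | intermediate (not isolated)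
18 | 1-(TBDPS-oxymethyl)-8-(TBS-oxymethyl)-2-oxabicyclo[3.2.1]oct-3-ene | CC(C)(C)[Si](C)(C)OC[C@@H]1[C@H]2CC[C@]1(CO[Si](c3ccccc3)(c3ccccc3)C(C)(C)C)OC=C2 | intermediate
19 | 4-iodo-1-(TBDPS-oxymethyl)-8-(TBS-oxymethyl)-2-oxabicyclo[3.2.1]oct-3-ene | CC(C)(C)[Si](C)(C)OC[C@@H]1[C@H]2CC[C@]1(CO[Si](c3ccccc3)(c3ccccc3)C(C)(C)C)OC=C2I | intermediate
20 | [4-iodo-1-(TBDPS-oxymethyl)-2-oxabicyclo[3.2.1]oct-3-en-8-yl]methanol | OC[C@@H]1[C@H]2CC[C@]1(CO[Si](c3ccccc3)(c3ccccc3)C(C)(C)C)OC=C2I | intermediate
21 | 4-iodo-1-(TBDPS-oxymethyl)-2-oxabicyclo[3.2.1]oct-3-ene-8-carbaldehyde (fragment A) | O=C[C@@H]1[C@H]2CC[C@]1(CO[Si](c3ccccc3)(c3ccccc3)C(C)(C)C)OC=C2I | intermediate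
22 | (R)-2,3-O-isopropylideneglyceraldehyde | O=C[C@H]1COC(C)(C)O1 | starting material
23 | (4S)-4-(2,2-dibromoethenyl)-2,2-dimethyl-1,3-dioxolane | BrC(Br)=C[C@H]1COC(C)(C)O1 | intermediate
24 | lithium acetylide of (4S)-4-ethynyl-2,2-dimethyl-1,3-dioxolane | [Li]C#C[C@H]1COC(C)(C)O1 | intermediate (not isolated)
25 | methyl 3-[(4S)-2,2-dimethyl-1,3-dioxolan-4-yl]prop-2-ynoate | COC(=O)C#C[C@H]1COC(C)(C)O1 | intermediate
26 | methyl (4S)-4,5-dihydroxypent-2-ynoate | COC(=O)C#C[C@H](O)CO | intermediate
27 | methyl (4S)-4-hydroxy-5-(TBS-oxy)pent-2-ynoate | COC(=O)C#C[C@H](O)CO[Si](C)(C)C(C)(C)C | intermediate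
28 | (S)-2-methylbutanoic acid | CC[C@H](C)C(=O)O | starting material
29 | methyl (4S)-4-{[(2S)-2-methylbutanoyl]oxy}-5-(TBS-oxy)pent-2-ynoate | COC(=O)C#C[C@H](OC(=O)[C@@H](C)CC)CO[Si](C)(C)C(C)(C)C | intermediate
30 | methyl (4S)-2-(diisobutylalumanyl)-4-{[(2S)-2-methylbutanoyl]oxy}-5-(TBS-oxy)pent-2-enoate (C8 cis to the ester) | COC(=O)/C([Al](CC(C)C)CC(C)C)=C\[C@H](OC(=O)[C@@H](C)CC)CO[Si](C)(C)C(C)(C)C | intermediate (not isolated)
31 | methyl (2Z,4S)-4-{[(2S)-2-methylbutanoyl]oxy}-2-(Bpin-methyl)-5-(TBS-oxy)pent-2-enoate (fragment B) | COC(=O)/C(CB1OC(C)(C)C(C)(C)O1)=C\[C@H](OC(=O)[C@@H](C)CC)CO[Si](C)(C)C(C)(C)C | intermediate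
32 | anti homoallylic pinacol borate: methyl ester with C6–O–Bpin, C11=C13 in place, lactone still open | C=C(C(=O)OC)[C@H]([C@H](OC(=O)[C@@H](C)CC)CO[Si](C)(C)C(C)(C)C)[C@H](OB1OC(C)(C)C(C)(C)O1)[C@@H]1[C@H]2CC[C@]1(CO[Si](c3ccccc3)(c3ccccc3)C(C)(C)C)OC=C2I | intermediate (not isolated)
33 | trans α-methylene-γ-butyrolactone: 3-methylideneoxolan-2-one with the fragment A bicycle on C5 (guaiane C6) and the 1-acyloxy-2-(TBS-oxy)ethyl group on C4 (guaiane C7) | C=C1C(=O)O[C@@H]([C@H]1[C@H](OC(=O)[C@@H](C)CC)CO[Si](C)(C)C(C)(C)C)[C@@H]1[C@H]2CC[C@]1(CO[Si](c3ccccc3)(c3ccccc3)C(C)(C)C)OC=C2I | intermediate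
34 | C9 primary alcohol of 33 | C=C1C(=O)O[C@@H]([C@H]1[C@H](OC(=O)[C@@H](C)CC)CO)[C@@H]1[C@H]2CC[C@]1(CO[Si](c3ccccc3)(c3ccccc3)C(C)(C)C)OC=C2I | intermediate
35 | C9 aldehyde | C=C1C(=O)O[C@@H]([C@H]1[C@H](OC(=O)[C@@H](C)CC)C=O)[C@@H]1[C@H]2CC[C@]1(CO[Si](c3ccccc3)(c3ccccc3)C(C)(C)C)OC=C2I | intermediate
36 | tricyclic 9α-alcohol, 8β-(2S)-2-methylbutanoate, 15-O-TBDPS | C=C1C(=O)O[C@H]2[C@H]1[C@H](OC(=O)[C@@H](C)CC)[C@@H](O)C1=CO[C@@]3(CO[Si](c4ccccc4)(c4ccccc4)C(C)(C)C)CC[C@@H]1[C@@H]23 | intermediate
37 | 9α-acetate, 15-O-TBDPS | C=C1C(=O)O[C@H]2[C@H]1[C@H](OC(=O)[C@@H](C)CC)[C@@H](OC(C)=O)C1=CO[C@@]3(CO[Si](c4ccccc4)(c4ccccc4)C(C)(C)C)CC[C@@H]1[C@@H]23 | intermediate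
38 | CNP0013863.2 | C=C1C(=O)O[C@H]2[C@H]1[C@H](OC(=O)[C@@H](C)CC)[C@@H](OC(C)=O)C1=CO[C@@]3(CO)CC[C@@H]1[C@@H]23 | target

**Step count and risks**

Total: 26 steps. Longest linear sequence: 20 steps (steps 1–14, then 21–26); fragment B takes 6 steps (15–20).

Steps most likely to fail:

1. Step 21. Bond formation at the hindered formyl carbon may be slow at the temperature needed, which would let C5 epimerise or let the addition leak through a boat transition state to the cis-lactone. The facial argument also rests on two directing elements being matched, which is reasoned, not established. Fallback: a different allyl donor activated at low temperature, with C–C bond formation separated from lactonisation. It sets out from 31 and 21. Compound 31 is converted with KHF2 in aqueous methanol into the potassium trifluoroborate F1. F1 and 21 are treated with BF3·OEt2 in CH2Cl2 at −78 °C, where the allyldifluoroborane formed in the flask adds through the same closed chair within minutes (known for allyl- and crotyltrifluoroborates) and should give the anti hydroxy ester F2 after work-up. F2 is lactonised with PPTS (cat.) in toluene at 50 °C, and the route is rejoined at 33.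

2. Step 20. The aluminium hydride may reduce the C8 ester or the methyl ester, and the alkene geometry may be lost through the allenolate form before alkylation. Fallback: stepwise palladium chemistry from 29. Hydrostannation (Bu3SnH, Pd(PPh3)4 cat., THF, 0 °C; syn addition with tin at C11) should give the α-stannyl enoate F3. Iododestannylation (I2, CH2Cl2, 0 °C) gives with retention the α-iodo enoate F4. Negishi coupling of F4 with IZnCH2Bpin (from ICH2Bpin and zinc dust; Pd(PPh3)4 cat., THF, rt) rejoins the route at 31.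

3. Step 24. Facial selectivity at C9 may be poor during ring closure, since the pseudo-equatorial argument is only qualitative. Fallback: set C9 by reduction instead of by the C–C bond formation. The mixture of 36 and its C9 epimer is oxidised with Dess–Martin periodinane to the C9 ketone F5. F5 is reduced with (S)-2-methyl-CBS-oxazaborolidine and catecholborane in toluene at −78 °C; with the alkenyl carbon C10 as the large group this catalyst should deliver the 9α-alcohol, and the route is rejoined at 36.

**Further compounds**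

F1 | step 21 | potassium trifluoroborate corresponding to 31 | COC(=O)/C(C[B-](F)(F)F)=C\[C@H](OC(=O)[C@@H](C)CC)CO[Si](C)(C)C(C)(C)C.[K+]
F2 | step 21 | anti hydroxy ester (open form of 33 with C6–OH and methyl ester) | C=C(C(=O)OC)[C@H]([C@H](OC(=O)[C@@H](C)CC)CO[Si](C)(C)C(C)(C)C)[C@H](O)[C@@H]1[C@H]2CC[C@]1(CO[Si](c3ccccc3)(c3ccccc3)C(C)(C)C)OC=C2I
F3 | step 20 | methyl (2E,4S)-4-{[(2S)-2-methylbutanoyl]oxy}-5-(TBS-oxy)-2-(tributylstannyl)pent-2-enoate | COC(=O)/C([Sn](CCCC)(CCCC)CCCC)=C\[C@H](OC(=O)[C@@H](C)CC)CO[Si](C)(C)C(C)(C)C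
F4 | step 20 | methyl (2E,4S)-2-iodo-4-{[(2S)-2-methylbutanoyl]oxy}-5-(TBS-oxy)pent-2-enoate | COC(=O)/C(I)=C\[C@H](OC(=O)[C@@H](C)CC)CO[Si](C)(C)C(C)(C)C
F5 | step 24 | C9 ketone corresponding to 36 | C=C1C(=O)O[C@H]2[C@H]1[C@H](OC(=O)[C@@H](C)CC)C(=O)C1=CO[C@@]3(CO[Si](c4ccccc4)(c4ccccc4)C(C)(C)C)CC[C@@H]1[C@@H]23
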